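The earlier runs and the new flask stem from a simulated flask for an exercise.

The meeting took up two flasks.

| setting | zeta | beta | birch | cedar |
|---|---|---|---|---|
| starting material | 0.50 M | 0.75 M | 0.50 M | 0.50 M |
| remark | run made earlier | run made earlier | everything together in a closed stirred flask, run for 2.0 h | a single well-mixed tank run continuously and read at steady state, 2.0 h in it on average |
| time |  |  | 2.0 h |  |

| run | time / min | target / % | starting material / % |
|---|---|---|---|
| zeta | 15.0 | 6 | 67 |
| zeta | 40.0 | 15 | 46 |
| zeta | 80.0 | 28 | 28 |
| zeta | 120 | 29 | 19 |
| beta | 5.00 | 0 | 82 |
| beta | 12.0 | 5 | 71 |
| beta | 25.0 | 10 | 58 |
| beta | 40.0 | 17 | 47 |

(scatter of a reading: 1.5 percentage points)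

- the set-up with the highest amount of target at the outlet or at the end, in percent of the starting material put in ("none" if the first two lie within 2 percentage points) (birch / cedar / none)
- amount of target at the outlet or at the end, in percent of the starting material put in, birch
- amount of target at the outlet or at the end, in percent of the starting material put in, cedar

- the stated concentrations are those of everything mixed, before any reaction; amounts are the same in each set-up
- the earlier runs were made in a closed, stirred flask
- a reading or a percentage of target counts all its forms, free or not
- a reading of starting material is of its free form alone

I proposed carrying a yield read from the zeta run into cedar, the tank. The exposure is the area under the free fraction of starting material against time, which for a tank is the mean residence time times the outlet fraction. By trapezoids, the zeta run reaches 50.9 min of exposure by 120 min, when its target reads 29 %, so the exposure yield, target read per minute of exposure, is 0.00570 /min.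

For cedar I took the tail of the zeta run as one decay of constant 0.0111 /min, which extrapolates back to 71.6 %. Treating the early drop as instantaneous, I reckoned an outlet fraction of 30.8 % and so 21.1 % target. Birch repeats the zeta charge and time, so I expected it near that reading of 29 %.

The forecaster reported 30 % for birch, 23 % for cedar and birch as best, arguing that “the tank output is the Laplace-weighted batch curve”. That cedar figure stands above mine, though we agreed on the order.

Birch gave 31.4 % and cedar 22.4 %, so birch leads by 9 percentage points, wider than the margin of 2 points.

    starting material + target ⇌ idle adduct, settled at all times (K = 6.30 /M)
    intermediate → decomposed reagent (k = 0.0230 /min)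
    intermediate → target (k = 0.0280 /min)
    starting material ⇌ intermediate (K = 0.370, k = 0.0430 /min)
    target → over-reaction product (k = 0.00320 /min)

Cedar's outlet held 32.3 % free starting material, and the exposure yield applied to that fraction over 2.0 h gives 22.1 % target. The beta run reaches an exposure of 26.2 min by its last reading, where the same yield gives 14.9 % and the run holds 16.3 % target.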